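**Retrosynthetic overview**
1. Target 16 ⇐ dioxolane 15 (the enone is unmasked last, so a free hydroxy-enone never exists) ⇐ Stille union of vinylstannane 13 with (Z)-3-iodobut-2-enoic acid 14.
2. Key disconnection: the neopentyl ester C–O bond, from alcohol 11 and prochiral 3-hydroxy-3-methylglutaric anhydride 12; this one bond joins the two halves and sets the glutarate 3R centre.
3. 11 ⇐ (S)-β-hydroxy ketone 8 by chelation-controlled vinyl addition (sets C1′ relative to C6′); 8 ⇐ silyl dienol ether 6 by asymmetric hydroxymethylation (sets quaternary C6′).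
4. Rings: no carbocycle is built; the six-membered ring is the dearomatised ring of 2,6-dimethylphenol 1. The only ring formed is the temporary dioxolane (step 1), opened in step 7.

Assumption: the SMILES is taken literally, i.e. ring (1′R,6′S) with the acyloxymethyl group cis to the dienoic acid chain and trans to the tertiary OH, glutarate (3R); compounds 9, 12 and 14 are bought.

**Route**

Step 1
Reactants: 1 2,6-dimethylphenol; 2 ethylene glycol
Product: 4 7,9-dimethyl-1,4-dioxaspiro[4.5]deca-6,9-dien-8-one, via 4-(2-hydroxyethoxy)-2,6-dimethylphenol 3 (not isolated)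
Conditions: PhI(OAc)2 (2.2 equiv), HOCH2CH2OH, 0 °C → rt
Reagents that add atoms: none
Why: Hypervalent-iodine oxidative dearomatisation (two successive para-oxidations, ortho positions blocked) gives the p-quinone monoketal, with the ketal on the unhindered carbon and the methyl-flanked ketone left free.

Step 2
Reactants: 4 7,9-dimethyl-1,4-dioxaspiro[4.5]deca-6,9-dien-8-one
Product: 6 trimethyl[(7,9-dimethyl-1,4-dioxaspiro[4.5]deca-6,8-dien-8-yl)oxy]silane, via lithium dienolate 5 (not isolated)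
Conditions: L-Selectride (1.05 equiv), THF, −78 °C; then TMSCl, Et3N, −78 → 0 °C
Reagents that add atoms: chlorotrimethylsilane, C[Si](C)(C)Cl
Why: Conjugate (1,4) hydride reduction of the cross-conjugated dienone (the carbonyl is shielded by two α-methyls; both enone arms are equivalent) gives one regiodefined enolate, which is trapped by O-silylation.

Step 3
Reactants: 6 trimethyl[(7,9-dimethyl-1,4-dioxaspiro[4.5]deca-6,8-dien-8-yl)oxy]silane; 7 formaldehyde
Product: 8 (9S)-9-(hydroxymethyl)-7,9-dimethyl-1,4-dioxaspiro[4.5]dec-6-en-8-one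
Conditions: 37% aq. HCHO (5 equiv), Sc(OTf)3 (10 mol%), (R,R)-6,6′-bis(1-hydroxy-2,2-dimethylpropyl)-2,2′-bipyridine (12 mol%; antipode if the first run gives 9R), DME/H2O 9:1, −20 °C
Reagents that add atoms: none
Why: Kobayashi-type aqueous asymmetric Mukaiyama aldol (hydroxymethylation), known to give α-methyl-α-hydroxymethyl quaternary ketones from cyclic 2-methyl silyl enol ethers conjugated to an sp2 carbon; the Sc–bipyridine-bound formaldehyde attacks one enantiotopic face of the enol carbon and sets C9 (S).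

Step 4
Reactants: 8 (9S)-9-(hydroxymethyl)-7,9-dimethyl-1,4-dioxaspiro[4.5]dec-6-en-8-one; 9 (E)-1,2-bis(tributylstannyl)ethene
Product: 11 (8R,9S)-9-(hydroxymethyl)-7,9-dimethyl-8-[(E)-2-(tributylstannyl)ethenyl]-1,4-dioxaspiro[4.5]dec-6-en-8-ol, via chloromagnesium alkoxide 10 (not isolated)
Conditions: 8, t-BuMgCl (1.0 equiv), THF, −78 °C; then (E)-Bu3SnCH=CHLi (1.6 equiv, from 9 + n-BuLi, THF, −78 °C), −78 → −30 °C; aq. NH4Cl
Reagents that add atoms: none
Why: 1,2-Addition of the Corey–Wollenberg stannylvinyllithium under Cram-chelate control: the magnesium alkoxide chelates the non-enolisable ketone, holding CH2O pseudo-equatorial and the C9 methyl pseudo-axial, so the nucleophile enters axially anti to that methyl and ends cis to CH2OH (8R).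

Step 5 (key step)
Reactants: 11 (8R,9S)-9-(hydroxymethyl)-7,9-dimethyl-8-[(E)-2-(tributylstannyl)ethenyl]-1,4-dioxaspiro[4.5]dec-6-en-8-ol; 12 3-hydroxy-3-methylglutaric anhydride
Product: 13 (3R)-3-hydroxy-5-{[(8R,9S)-8-hydroxy-7,9-dimethyl-8-[(E)-2-(tributylstannyl)ethenyl]-1,4-dioxaspiro[4.5]dec-6-en-9-yl]methoxy}-3-methyl-5-oxopentanoic acid
Conditions: 12 (1.5 equiv), quinidine- or quinine-derived 9-amino-9-deoxy-epi-cinchona squaramide bearing a 3,5-(CF3)2C6H3NH arm (10 mol%; the pseudoenantiomer that gives the 3R ester), MTBE, −20 °C; cold pH 4.5 citrate work-up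
Reagents that add atoms: none
Why: Proposed new method: catalyst-controlled desymmetrising alcoholysis of prochiral anhydride 12 by a complex, hindered primary alcohol used as the limiting reagent — the squaramide N–H pair binds the carbonyl that becomes the carboxylate, the free C–OH of 12 hydrogen-bonds to the catalyst so that OH and CH3 on the prochiral carbon are told apart, and the quinuclidine acts as general base for the primary OH of 11, which attacks the carbonyl of the pro-R arm (sets 3R; the tertiary OH is inert); the closest known reaction is the cinchona squaramide/thiourea- or (DHQD)2AQN-catalysed methanolysis of 3-substituted glutaric and meso anhydrides.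

Step 6
Reactants: 13 (3R)-3-hydroxy-5-{[(8R,9S)-8-hydroxy-7,9-dimethyl-8-[(E)-2-(tributylstannyl)ethenyl]-1,4-dioxaspiro[4.5]dec-6-en-9-yl]methoxy}-3-methyl-5-oxopentanoic acid; 14 (2Z)-3-iodobut-2-enoic acid
Product: 15 (2Z,4E)-5-[(8R,9S)-9-({[(3R)-4-carboxy-3-hydroxy-3-methylbutanoyl]oxy}methyl)-8-hydroxy-7,9-dimethyl-1,4-dioxaspiro[4.5]dec-6-en-8-yl]-3-methylpenta-2,4-dienoic acid
Conditions: Pd2(dba)3 (2.5 mol%), AsPh3 (20 mol%), i-Pr2NEt (3 equiv), NMP, 25 °C, dark
Reagents that add atoms: none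
Why: Stille cross-coupling goes with retention at both sp2 partners and gives the 2Z,4E-dienoic acid; the amine keeps both acids as spectator carboxylates and suppresses protodestannylation.

Step 7
Reactants: 15 (2Z,4E)-5-[(8R,9S)-9-({[(3R)-4-carboxy-3-hydroxy-3-methylbutanoyl]oxy}methyl)-8-hydroxy-7,9-dimethyl-1,4-dioxaspiro[4.5]dec-6-en-8-yl]-3-methylpenta-2,4-dienoic acid
Product: 16 (2Z,4E)-5-[(1R,6S)-6-({[(3R)-4-carboxy-3-hydroxy-3-methylbutanoyl]oxy}methyl)-1-hydroxy-2,6-dimethyl-4-oxocyclohex-2-en-1-yl]-3-methylpenta-2,4-dienoic acid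
Conditions: 1 M aq. HCl/acetone 1:4, 0 °C → rt, 1–2 h, dark
Reagents that add atoms: water, O
Why: Acid-catalysed acetal hydrolysis of the allylic dioxolane is fast (allyl-stabilised oxocarbenium) and gives the conjugated enone, while the neopentyl ester, both tertiary alcohols and the diene acid are untouched and the acylated CH2O cannot undergo oxa-Michael closure.

**Compound list**
1 | 2,6-dimethylphenol | Cc1cccc(C)c1O | starting material
2 | ethylene glycol | OCCO | starting material
3 | 4-(2-hydroxyethoxy)-2,6-dimethylphenol | Cc1cc(OCCO)cc(C)c1O | intermediate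
4 | 7,9-dimethyl-1,4-dioxaspiro[4.5]deca-6,9-dien-8-one | CC1=CC2(OCCO2)C=C(C)C1=O | intermediate
5 | lithium 7,9-dimethyl-1,4-dioxaspiro[4.5]deca-6,8-dien-8-olate | CC1=CC2(OCCO2)CC(C)=C1[O-].[Li+] | intermediate
6 | trimethyl[(7,9-dimethyl-1,4-dioxaspiro[4.5]deca-6,8-dien-8-yl)oxy]silane | CC1=CC2(OCCO2)CC(C)=C1O[Si](C)(C)C | intermediate
7 | formaldehyde | C=O | starting material
8 | (9S)-9-(hydroxymethyl)-7,9-dimethyl-1,4-dioxaspiro[4.5]dec-6-en-8-one | CC1=CC2(OCCO2)C[C@@](C)(CO)C1=O | intermediate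
9 | (E)-1,2-bis(tributylstannyl)ethene | CCCC[Sn](CCCC)(CCCC)/C=C/[Sn](CCCC)(CCCC)CCCC | starting material
10 | chloromagnesium [(9S)-7,9-dimethyl-8-oxo-1,4-dioxaspiro[4.5]dec-6-en-9-yl]methoxide | CC1=CC2(OCCO2)C[C@@](C)(CO[Mg]Cl)C1=O | intermediate
11 | (8R,9S)-9-(hydroxymethyl)-7,9-dimethyl-8-[(E)-2-(tributylstannyl)ethenyl]-1,4-dioxaspiro[4.5]dec-6-en-8-ol | CC1=CC2(OCCO2)C[C@@](C)(CO)[C@@]1(O)/C=C/[Sn](CCCC)(CCCC)CCCC | intermediate
12 | 3-hydroxy-3-methylglutaric anhydride (4-hydroxy-4-methyloxane-2,6-dione) | CC1(O)CC(=O)OC(=O)C1 | starting material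
13 | (3R)-3-hydroxy-5-{[(8R,9S)-8-hydroxy-7,9-dimethyl-8-[(E)-2-(tributylstannyl)ethenyl]-1,4-dioxaspiro[4.5]dec-6-en-9-yl]methoxy}-3-methyl-5-oxopentanoic acid | CC1=CC2(OCCO2)C[C@@](C)(COC(=O)C[C@](C)(O)CC(=O)O)[C@@]1(O)/C=C/[Sn](CCCC)(CCCC)CCCC | intermediate
14 | (2Z)-3-iodobut-2-enoic acid | C/C(I)=C/C(=O)O | starting material
15 | (2Z,4E)-5-[(8R,9S)-9-({[(3R)-4-carboxy-3-hydroxy-3-methylbutanoyl]oxy}methyl)-8-hydroxy-7,9-dimethyl-1,4-dioxaspiro[4.5]dec-6-en-8-yl]-3-methylpenta-2,4-dienoic acid | CC1=CC2(OCCO2)C[C@@](C)(COC(=O)C[C@](C)(O)CC(=O)O)[C@@]1(O)/C=C/C(C)=C\C(=O)O | intermediate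
16 | (2Z,4E)-5-[(1R,6S)-6-({[(3R)-4-carboxy-3-hydroxy-3-methylbutanoyl]oxy}methyl)-1-hydroxy-2,6-dimethyl-4-oxocyclohex-2-en-1-yl]-3-methylpenta-2,4-dienoic acid | CC1=CC(=O)C[C@@](C)(COC(=O)C[C@](C)(O)CC(=O)O)[C@@]1(O)/C=C/C(C)=C\C(=O)O | target

**Totals**
Total step count: 7. Longest linear sequence: 7 (1 → 4 → 6 → 8 → 11 → 13 → 15 → 16).

**Three steps most likely to fail**

Step 5 (the proposed new step). The risks are weak OH/CH3 discrimination at the prochiral carbon of 12 and slow acylation of a neopentyl alcohol. Fallback with known chemistry, setting out from 11 and returning at 13: the stereocentre is bought in instead of made. The known pig-liver-esterase half-hydrolysis of dimethyl 3-hydroxy-3-methylglutarate gives (3S)-3-hydroxy-5-methoxy-3-methyl-5-oxopentanoic acid F5. Its free acid is coupled to 11 (EDC, DMAP, CH2Cl2) to give 1-methyl 5-{[(8R,9S)-8-hydroxy-7,9-dimethyl-8-[(E)-2-(tributylstannyl)ethenyl]-1,4-dioxaspiro[4.5]dec-6-en-9-yl]methyl} (3R)-3-hydroxy-3-methylpentanedioate F6. The unhindered methyl ester is then cleaved selectively with Me3SnOH (DCE, 60 °C) to give 13. Because the arm that was the free acid becomes the ester arm, the S half-ester delivers the 3R product. This material also serves as the reference for assigning the configuration from step 5.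

Step 3. The risks are modest ee on this dienol ether and partial ketal loss or protodesilylation in the aqueous Lewis-acid medium. Fallback by resolution, setting out from 6 and returning at 8: ligand-free hydroxymethylation (aq. HCHO, Yb(OTf)3, THF/H2O) gives racemic 9-(hydroxymethyl)-7,9-dimethyl-1,4-dioxaspiro[4.5]dec-6-en-8-one F1. Lipase-catalysed kinetic resolution (a lipase of the required sense chosen by screening, e.g. lipase PS; vinyl acetate, MTBE) then acetylates the R alcohol to [(9R)-7,9-dimethyl-8-oxo-1,4-dioxaspiro[4.5]dec-6-en-9-yl]methyl acetate F2. F2 is removed by chromatography, leaving unreacted 8.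

Step 4. The risks are that the facial selectivity rests on a chelation model and that the stannylvinyllithium is a bulky, basic reagent. Fallback, setting out from 8 and returning at 11: the C–C bond is made with a minimal sp nucleophile and the C–Sn bond afterwards. The magnesium alkoxide of 8 is treated with the cerium acetylide of (trimethylsilyl)acetylene (n-BuLi, CeCl3, THF, −78 °C) to give (8R,9S)-9-(hydroxymethyl)-7,9-dimethyl-8-[(trimethylsilyl)ethynyl]-1,4-dioxaspiro[4.5]dec-6-en-8-ol F3, and the minor C8 epimer is removed at this stage by crystallisation or chromatography. K2CO3/MeOH gives (8R,9S)-8-ethynyl-9-(hydroxymethyl)-7,9-dimethyl-1,4-dioxaspiro[4.5]dec-6-en-8-ol F4. Pd-catalysed hydrostannation (Bu3SnH, PdCl2(PPh3)2, THF), which places tin at the distal carbon of a tertiary propargylic alcohol, gives the E-vinylstannane 11.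

**Further compounds**
F1 | step 3 | racemic 9-(hydroxymethyl)-7,9-dimethyl-1,4-dioxaspiro[4.5]dec-6-en-8-one | CC1=CC2(OCCO2)CC(C)(CO)C1=O
F2 | step 3 | [(9R)-7,9-dimethyl-8-oxo-1,4-dioxaspiro[4.5]dec-6-en-9-yl]methyl acetate | CC1=CC2(OCCO2)C[C@](C)(COC(C)=O)C1=O
F3 | step 4 | (8R,9S)-9-(hydroxymethyl)-7,9-dimethyl-8-[(trimethylsilyl)ethynyl]-1,4-dioxaspiro[4.5]dec-6-en-8-ol | CC1=CC2(OCCO2)C[C@@](C)(CO)[C@@]1(O)C#C[Si](C)(C)C
F4 | step 4 | (8R,9S)-8-ethynyl-9-(hydroxymethyl)-7,9-dimethyl-1,4-dioxaspiro[4.5]dec-6-en-8-ol | CC1=CC2(OCCO2)C[C@@](C)(CO)[C@@]1(O)C#C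
F5 | step 5 | (3S)-3-hydroxy-5-methoxy-3-methyl-5-oxopentanoic acid | OC(=O)C[C@](C)(O)CC(=O)OC
F6 | step 5 | 1-methyl 5-{[(8R,9S)-8-hydroxy-7,9-dimethyl-8-[(E)-2-(tributylstannyl)ethenyl]-1,4-dioxaspiro[4.5]dec-6-en-9-yl]methyl} (3R)-3-hydroxy-3-methylpentanedioate | CC1=CC2(OCCO2)C[C@@](C)(COC(=O)C[C@](C)(O)CC(=O)OC)[C@@]1(O)/C=C/[Sn](CCCC)(CCCC)CCCC
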